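Assumption: the target has no stereocentre (it is achiral), so "single enantiomer" needs no stereocontrol and the SMILES given is the compound made.

**Retrosynthetic overview**
- The 5,8-hydroquinone comes from the flavone-5,8-quinone, which comes from the 5-hydroxy-8-methoxyflavone by oxidative demethylation; the 5-OH is freed from the heptamethyl ether by peri-selective demethylation.
- The 3-methoxyflavone comes from the flavonol by O-methylation; the flavonol comes from a 2'-hydroxychalcone by Algar–Flynn–Oyamada oxidative cyclisation.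
- The chalcone comes from a Claisen–Schmidt aldol condensation of 2-hydroxy-3,4,6-trimethoxyacetophenone with 2,3,4-trimethoxybenzaldehyde; this C–C bond becomes C2–C3 of the flavone.
- The acetophenone comes from 1,2,3,5-tetramethoxybenzene (Friedel–Crafts acetylation with ortho-demethylation), made from 3,4,5-trimethoxyphenol.
- Rings A and B are bought; the pyranone ring C is the only ring formed (step 4).

**Route**

Step 1
Reactants: 1 3,4,5-trimethoxyphenol
Product: 2 1,2,3,5-tetramethoxybenzene
Conditions: MeI, K2CO3, acetone, reflux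
Reagents that add atoms: iodomethane, CI
Why: Williamson ether synthesis; the phenoxide is methylated by SN2 on MeI with nothing else in the molecule to compete.

Step 2
Reactants: 2 1,2,3,5-tetramethoxybenzene
Product: 4 2-hydroxy-3,4,6-trimethoxyacetophenone, via 2,3,4,6-tetramethoxyacetophenone 3 (not isolated)
Conditions: AcCl, AlCl3, Et2O, 0 °C to rt; then ice/dil. HCl
Reagents that add atoms: acetyl chloride, CC(Cl)=O
Why: Friedel–Crafts acylation at the only type of free ring position, then chelation-controlled AlCl3 cleavage of the more crowded ortho-methoxy (the one flanked by a second OMe) to the hydrogen-bonded o-hydroxy ketone.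

Step 3
Reactants: 4 2-hydroxy-3,4,6-trimethoxyacetophenone; 5 2,3,4-trimethoxybenzaldehyde
Product: 7 (E)-1-(2-hydroxy-3,4,6-trimethoxyphenyl)-3-(2,3,4-trimethoxyphenyl)prop-2-en-1-one, via racemic aldol adduct 6 (not isolated)
Conditions: KOH (50% aq.), EtOH, rt, 48 h; then dil. HCl, 0 °C
Reagents that add atoms: none
Why: Claisen–Schmidt aldol condensation of a methyl ketone enolate with a non-enolisable aldehyde, followed by E1cB dehydration to the conjugated E-chalcone, which erases the transient carbinol stereocentre.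

Step 4
Reactants: 7 the chalcone
Product: 9 3-hydroxy-5,7,8-trimethoxy-2-(2,3,4-trimethoxyphenyl)-4H-chromen-4-one, via trans-dihydroflavonol 8 (not isolated)
Conditions: 30% H2O2, 2 M aq. NaOH, MeOH, 0 °C to rt; then dil. HCl
Reagents that add atoms: hydrogen peroxide, OO
Why: Algar–Flynn–Oyamada reaction; phenoxide oxa-Michael closure with α-hydroxylation by peroxide gives the racemic dihydroflavonol, which is oxidised in situ to the achiral flavonol.

Step 5
Reactants: 9 the flavonol
Product: 10 3,5,7,8-tetramethoxy-2-(2,3,4-trimethoxyphenyl)-4H-chromen-4-one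
Conditions: MeI, K2CO3, acetone, reflux
Reagents that add atoms: iodomethane, CI
Why: Williamson O-methylation of the acidic 3-hydroxyl, the only free OH present.

Step 6
Reactants: 10 the heptamethoxyflavone
Product: 11 5-hydroxy-3,7,8-trimethoxy-2-(2,3,4-trimethoxyphenyl)-4H-chromen-4-one
Conditions: BCl3 (1.5 eq), CH2Cl2, −40 to 0 °C; then H2O
Reagents that add atoms: none
Why: Chelation-controlled Lewis-acid ether cleavage; boron bound to the C4 carbonyl forms a six-membered chelate with the peri 5-OMe, which is cleaved much faster than the 3-OMe or the non-chelated methoxy groups.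

Step 7
Reactants: 11 the 5-hydroxyflavone
Product: 12 3,7-dimethoxy-2-(2,3,4-trimethoxyphenyl)-4H-chromene-4,5,8-trione
Conditions: PhI(OAc)2 (1.1 eq), MeCN/H2O 3:1, 0 °C, 20 min
Reagents that add atoms: water, O
Why: Hypervalent-iodine oxidative demethylation of a p-methoxyphenol; water adds at C8 para to the activated phenol and loss of methanol gives the p-quinone, while the B ring (no free OH, no para-dioxygen pair) is left alone.

Step 8
Reactants: 12 the flavone-5,8-quinone
Product: 13 5,8-dihydroxy-3,7-dimethoxy-2-(2,3,4-trimethoxyphenyl)-4H-chromen-4-one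
Conditions: Na2S2O4, EtOAc/H2O (degassed), rt, N2
Reagents that add atoms: none
Why: Dithionite reduction of a p-quinone to the hydroquinone; it touches neither the pyranone nor the methyl ethers and creates no stereocentre.

**Compound list**
1 | 3,4,5-trimethoxyphenol | COc1cc(O)cc(OC)c1OC | starting material
2 | 1,2,3,5-tetramethoxybenzene | COc1cc(OC)c(OC)c(OC)c1 | intermediate
3 | 2,3,4,6-tetramethoxyacetophenone | CC(=O)c1c(OC)cc(OC)c(OC)c1OC | intermediate
4 | 2-hydroxy-3,4,6-trimethoxyacetophenone | CC(=O)c1c(O)c(OC)c(OC)cc1OC | intermediate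
5 | 2,3,4-trimethoxybenzaldehyde | COc1ccc(C=O)c(OC)c1OC | starting material
6 | (±)-3-hydroxy-1-(2-hydroxy-3,4,6-trimethoxyphenyl)-3-(2,3,4-trimethoxyphenyl)propan-1-one (racemic aldol adduct) | COc1ccc(C(O)CC(=O)c2c(O)c(OC)c(OC)cc2OC)c(OC)c1OC | intermediate
7 | (E)-1-(2-hydroxy-3,4,6-trimethoxyphenyl)-3-(2,3,4-trimethoxyphenyl)prop-2-en-1-one | COc1ccc(/C=C/C(=O)c2c(O)c(OC)c(OC)cc2OC)c(OC)c1OC | intermediate
8 | (±)-trans-3-hydroxy-5,7,8-trimethoxy-2-(2,3,4-trimethoxyphenyl)chroman-4-one (racemate; 2R,3R enantiomer drawn) | COc1ccc([C@H]2Oc3c(OC)c(OC)cc(OC)c3C(=O)[C@@H]2O)c(OC)c1OC | intermediate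
9 | 3-hydroxy-5,7,8-trimethoxy-2-(2,3,4-trimethoxyphenyl)-4H-chromen-4-one | COc1ccc(-c2oc3c(OC)c(OC)cc(OC)c3c(=O)c2O)c(OC)c1OC | intermediate
10 | 3,5,7,8-tetramethoxy-2-(2,3,4-trimethoxyphenyl)-4H-chromen-4-one | COc1ccc(-c2oc3c(OC)c(OC)cc(OC)c3c(=O)c2OC)c(OC)c1OC | intermediate
11 | 5-hydroxy-3,7,8-trimethoxy-2-(2,3,4-trimethoxyphenyl)-4H-chromen-4-one | COc1ccc(-c2oc3c(OC)c(OC)cc(O)c3c(=O)c2OC)c(OC)c1OC | intermediate
12 | 3,7-dimethoxy-2-(2,3,4-trimethoxyphenyl)-4H-chromene-4,5,8-trione | COc1ccc(C2=C(OC)C(=O)C3=C(O2)C(=O)C(OC)=CC3=O)c(OC)c1OC | intermediate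
13 | 5,8-dihydroxy-3,7-dimethoxy-2-(2,3,4-trimethoxyphenyl)-4H-chromen-4-one | COc1ccc(-c2oc3c(O)c(OC)cc(O)c3c(=O)c2OC)c(OC)c1OC | target

**Totals**
Total steps: 8. Longest linear sequence: 8 steps (1 to 13); aldehyde 5 enters at step 3.

**Steps most likely to fail, with fallbacks**

Step 4 (Algar–Flynn–Oyamada). The 6'-methoxy group of chalcone 7 can divert the reaction to the aurone. The fallback sets out from 7 and comes back at 9. Chalcone 7 is cyclised oxidatively with catalytic I2 in DMSO at 120 °C to 5,7,8-trimethoxy-2-(2,3,4-trimethoxyphenyl)-4H-chromen-4-one F1. The C2=C3 bond of F1 is then epoxidised with dimethyldioxirane (acetone/CH2Cl2, 0 °C) to racemic 2,3-epoxy-5,7,8-trimethoxy-2-(2,3,4-trimethoxyphenyl)chroman-4-one F2. Catalytic TsOH in CH2Cl2 opens the epoxide at C2 and tautomerisation gives flavonol 9.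

Step 7 (phenol to quinone). The electrophilic trione 12 may be over-oxidised or attacked by water as it forms. The fallback sets out from 11 and comes back at 12. Phenol 11 is oxidised with PhI(OAc)2 in anhydrous MeOH at 0 °C to the isolable quinone monoketal 3,7,8,8-tetramethoxy-2-(2,3,4-trimethoxyphenyl)-8H-chromene-4,5-dione F3. This masked quinone is purified and then hydrolysed with dilute aqueous acid in THF to 12 just before the reduction.

Step 6 (selective 5-O-demethylation). BCl3 may also cleave the 3-OMe or the central B-ring methoxy. The fallback sets out from 10 and comes back at 12, skipping 11. Heptamethyl ether 10 is treated with ceric ammonium nitrate in MeCN/H2O at 0 °C, which oxidatively demethylates the para-related 5,8-dimethoxy pair straight to quinone 12. This fallback makes no new compound (F0).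

**Further compounds**
F1 | step 4 | 5,7,8-trimethoxy-2-(2,3,4-trimethoxyphenyl)-4H-chromen-4-one | COc1ccc(-c2cc(=O)c3c(OC)cc(OC)c(OC)c3o2)c(OC)c1OC
F2 | step 4 | (±)-2,3-epoxy-5,7,8-trimethoxy-2-(2,3,4-trimethoxyphenyl)chroman-4-one (racemic, cis-fused oxirane) | COc1ccc(C23OC2C(=O)c2c(OC)cc(OC)c(OC)c2O3)c(OC)c1OC
F3 | step 7 | 3,7,8,8-tetramethoxy-2-(2,3,4-trimethoxyphenyl)-8H-chromene-4,5-dione | COc1ccc(C2=C(OC)C(=O)C3=C(O2)C(OC)(OC)C(OC)=CC3=O)c(OC)c1OC
F0 | step 6 | none | none
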